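**Retrosynthetic overview**

1. Target 21 comes from the (2S)-flavanone 7,3′-bis(MOM) ether 20 by acid methanolysis.
2. Ring C, the only ring made, is closed in 20 by rhodium-catalysed enantioselective intramolecular hydroacylation of 19, which forms C3–C4 and sets C2. The feature used is that the C4 carbonyl sits on C4a between the hydrogen-bonded C5–OH and the O1-bearing C8a (a 6-alkenyloxy-salicylaldehyde pattern), and that C3 is a methylene, the terminal carbon of a 1-arylvinyl ether on O1.
3. Aldehyde 19 comes from the symmetric ring A resorcinol 16 by magnesium-mediated ortho-formylation and 7-O-MOM protection; the vinyl ether of 16 comes from aryl ester 14 by titanium methylenation, then SEM removal.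
4. Ester 14 joins ring A phenol 7 (phloroglucinol: mono-silylation, SEM, directed metalation/prenylation) and ring B acid 13 (5-bromo-2-methoxyphenol: MOM, directed metalation/prenylation, Br to CO2H).
5. Rings A and B are bought as benzenes; ring C is formed in the penultimate step.

Key step: step 13

Abbreviations: prenyl = 3-methylbut-2-en-1-yl; MOM = methoxymethyl; SEM = [2-(trimethylsilyl)ethoxy]methyl; TIPS = triisopropylsilyl.

Remark: which bisphosphine antipode gives the (2S) configuration cannot be assigned from precedent on this substrate class. The DTBM-SEGPHOS antipode that leads to (2S)-20 is to be identified from the first run.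

**Step 1**
Reactants: 1 phloroglucinol (benzene-1,3,5-triol; threefold excess)
Product: 2 5-[(triisopropylsilyl)oxy]benzene-1,3-diol
Conditions: TIPSCl (1 equiv), imidazole, DMF, 0 °C → rt
Reagents that add atoms: triisopropylsilyl chloride, CC(C)[Si](Cl)(C(C)C)C(C)C
Why: Silyl ether formation is biased toward the mono-ether by the excess of the cheap, water-soluble triol, and it sets apart the oxygen that becomes O1 from the two that become O5 and O7.

**Step 2**
Reactants: 2 5-[(triisopropylsilyl)oxy]benzene-1,3-diol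
Product: 3 1,3-bis(SEM-oxy)-5-[(triisopropylsilyl)oxy]benzene
Conditions: SEMCl (2.5 equiv), i-Pr2NEt, CH2Cl2, 0 °C → rt
Reagents that add atoms: 2-(trimethylsilyl)ethoxymethyl chloride, C[Si](C)(C)CCOCCl
Why: O-Alkylation of both phenols (SEM acetal formation) under amine base leaves the aryl silyl ether intact and installs two fluoride-labile, ortho-directing groups.

**Step 3**
Reactants: 3 1,3-bis(SEM-oxy)-5-[(triisopropylsilyl)oxy]benzene; 4 prenyl bromide
Product: 6 2-prenyl-1,3-bis(SEM-oxy)-5-[(triisopropylsilyl)oxy]benzene, via aryllithium 5 (not isolated)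
Conditions: n-BuLi, THF, 0 °C; then CuI (10 mol %), 4, −78 °C → rt
Reagents that add atoms: none
Why: Directed ortho-metalation should occur at the one position flanked by two acetal oxygens (the sites beside the bulky silyl ether being shielded), and the aryllithium 5 is then allylated at the primary carbon of prenyl bromide under copper catalysis.

**Step 4**
Reactants: 6 2-prenyl-1,3-bis(SEM-oxy)-5-[(triisopropylsilyl)oxy]benzene
Product: 7 4-prenyl-3,5-bis(SEM-oxy)phenol
Conditions: Bu4NF (1.1 equiv), THF, 0 °C; then aq. NH4Cl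
Reagents that add atoms: none
Why: Fluoride desilylation cleaves the aryl TIPS ether at 0 °C, where aryl SEM ethers are inert, and frees the phenol that will carry the vinyl ether.

**Step 5**
Reactants: 8 5-bromo-2-methoxyphenol
Product: 9 4-bromo-1-methoxy-2-(methoxymethoxy)benzene
Conditions: MOMCl, i-Pr2NEt, CH2Cl2, 0 °C → rt
Reagents that add atoms: chloromethyl methyl ether, COCCl
Why: MOM ether formation protects the phenol and provides the directing group for the next metalation.

**Step 6**
Reactants: 9 4-bromo-1-methoxy-2-(methoxymethoxy)benzene; 4 prenyl bromide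
Product: 11 1-bromo-4-methoxy-3-(methoxymethoxy)-2-prenylbenzene, via aryllithium 10 (not isolated)
Conditions: LiN(i-Pr)2 (commercial solution, 1.05 equiv), THF, −78 °C; then CuI (10 mol %), 4, −78 → −40 °C
Reagents that add atoms: none
Why: The amide base deprotonates (without bromine–lithium exchange) the most acidic ring position, flanked by the MOM ether and bromine, as is known for 3-alkoxybromoarenes; the low temperature avoids aryne formation, and SN2 allylation then installs the prenyl group.

**Step 7**
Reactants: 11 1-bromo-4-methoxy-3-(methoxymethoxy)-2-prenylbenzene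
Product: 13 4-methoxy-3-(methoxymethoxy)-2-prenylbenzoic acid, via aryllithium 12 (not isolated)
Conditions: n-BuLi, THF, −78 °C; CO2, −78 °C → rt; then cold 1 M HCl to pH 3
Reagents that add atoms: carbon dioxide, O=C=O
Why: Bromine–lithium exchange followed by carboxylation of the aryllithium is a standard route to benzoic acids, and the MOM ether should survive the brief cold acidification.

**Step 8**
Reactants: 7 4-prenyl-3,5-bis(SEM-oxy)phenol; 13 4-methoxy-3-(methoxymethoxy)-2-prenylbenzoic acid
Product: 14 4-prenyl-3,5-bis(SEM-oxy)phenyl 4-methoxy-3-(methoxymethoxy)-2-prenylbenzoate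
Conditions: DCC, DMAP (20 mol %), CH2Cl2, 0 °C → rt
Reagents that add atoms: none
Why: Steglich esterification joins an unhindered phenol to a benzoic acid with a single ortho substituent under neutral conditions that leave all acetals intact.

**Step 9**
Reactants: 14 4-prenyl-3,5-bis(SEM-oxy)phenyl 4-methoxy-3-(methoxymethoxy)-2-prenylbenzoate
Product: 15 4-prenyl-3,5-bis(SEM-oxy)phenyl 1-[4-methoxy-3-(methoxymethoxy)-2-prenylphenyl]ethenyl ether
Conditions: Cp2TiMe2 (3 equiv), toluene/THF, 65–70 °C, dark; filtration through basic alumina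
Reagents that add atoms: dimethyltitanocene, C[Ti](C)(C1C=CC=C1)C1C=CC=C1
Why: Petasis methylenation (thermally generated Cp2Ti=CH2, [2+2] addition to the ester carbonyl and cycloreversion) turns the ester into the 1-arylvinyl aryl ether without Lewis-acidic aluminium, and it tolerates acetals, silanes and trisubstituted alkenes.

**Step 10**
Reactants: 15 4-prenyl-3,5-bis(SEM-oxy)phenyl 1-[4-methoxy-3-(methoxymethoxy)-2-prenylphenyl]ethenyl ether
Product: 16 5-({1-[4-methoxy-3-(methoxymethoxy)-2-prenylphenyl]ethenyl}oxy)-2-prenylbenzene-1,3-diol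
Conditions: Bu4NF (8 equiv), ethylenediamine, DMF, 70 °C; then cold aq. NH4Cl
Reagents that add atoms: none
Why: Fluoride-induced fragmentation of both aryl SEM ethers is a basic deprotection that spares the acid-labile enol ether and the MOM ether, and ethylenediamine takes up the formaldehyde released so that the electron-rich phenoxide is not hydroxymethylated.

**Step 11**
Reactants: 16 5-({1-[4-methoxy-3-(methoxymethoxy)-2-prenylphenyl]ethenyl}oxy)-2-prenylbenzene-1,3-diol
Product: 18 2,4-dihydroxy-6-({1-[4-methoxy-3-(methoxymethoxy)-2-prenylphenyl]ethenyl}oxy)-3-prenylbenzaldehyde, via hydroxymethyl phenol 17 (not isolated)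
Conditions: MgCl2 (anhydrous), Et3N, (CH2O)n, THF, 65 °C; then cold aq. NaH2PO4
Reagents that add atoms: paraformaldehyde (as formaldehyde), C=O
Why: Magnesium-mediated ortho-formylation of phenols (Casnati–Skattebøl) is ortho-specific and runs in basic medium; the two open ortho positions of the symmetric resorcinol are equivalent, the hydroxymethyl phenol 17 is oxidised in the flask by hydride transfer to a second formaldehyde, and the first formyl group deactivates the ring against a second.

**Step 12**
Reactants: 18 2,4-dihydroxy-6-({1-[4-methoxy-3-(methoxymethoxy)-2-prenylphenyl]ethenyl}oxy)-3-prenylbenzaldehyde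
Product: 19 2-hydroxy-4-(methoxymethoxy)-6-({1-[4-methoxy-3-(methoxymethoxy)-2-prenylphenyl]ethenyl}oxy)-3-prenylbenzaldehyde
Conditions: MOMCl (1.1 equiv), i-Pr2NEt, CH2Cl2, 0 °C
Reagents that add atoms: chloromethyl methyl ether, COCCl
Why: The hydroxyl para to the formyl group is the more acidic and is not tied up in the hydrogen bond to the carbonyl, so one equivalent of MOMCl should alkylate it selectively, as is standard for 2,4-dihydroxybenzaldehydes.

**Step 13**
Reactants: 19 2-hydroxy-4-(methoxymethoxy)-6-({1-[4-methoxy-3-(methoxymethoxy)-2-prenylphenyl]ethenyl}oxy)-3-prenylbenzaldehyde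
Product: 20 (2S)-5-hydroxy-2-[4-methoxy-3-(methoxymethoxy)-2-prenylphenyl]-7-(methoxymethoxy)-6-prenyl-2,3-dihydro-4H-chromen-4-one
Conditions: [Rh(cod)Cl]2 (2.5 mol %), DTBM-SEGPHOS (5.5 mol %, antipode giving the (2S)-flavanone), NaB[3,5-(CF3)2C6H3]4 (6 mol %), 4 Å molecular sieves, THF, 60 °C, argon, no base
Reagents that add atoms: none
Why: Proposed new method: the cationic monovalent rhodium–bisphosphine fragment, held at the vinyl ether (alkene and O1), should add oxidatively into the formyl C–H bond, which the C5–OH···O=C hydrogen bond keeps turned toward O1, to give an acyl hydride of trivalent rhodium; the 1,1-disubstituted alkene then inserts into Rh–H with hydride going to C2, and C–C reductive elimination from the resulting seven-membered rhodacycle joins the acyl carbon C4 to C3. The closest known reaction type is the rhodium–bisphosphine-catalysed enantioselective intramolecular hydroacylation of 1,1-disubstituted alkenes held ortho to an aryl aldehyde (2-(1-substituted vinyl)benzaldehydes to 3-substituted indanones, N-vinyl heteroaryl aldehydes to five-membered ketones), together with rhodium hydroacylations of salicylaldehydes; an oxygen-tethered 1-arylvinyl ether closing to a six-membered ketone has not been shown. Ring C closes in a formal 6-endo-trig mode, both alkene carbons ending inside the ring. The only new stereocentre, C2, is set in the hydride insertion step, and its (S) configuration is controlled by the chiral bisphosphine, which selects the alkene face presented to Rh–H. The step needs hydride delivery to C2 and not to C3, and hydroacylation faster than decarbonylation: insertion the other way would put rhodium on a fully substituted, oxygen-bearing benzylic carbon and lead to a quaternary 2-aryl-2-methylbenzofuranone, which the hindered internal alkene carbon disfavours, while chelation by the tethered vinyl ether keeps the acyl hydride saturated. The reaction is run without base because a phenoxide O,C-chelate would hold rhodium on the C5 side of the acyl carbon, out of reach of the alkene on O1.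

**Step 14**
Reactants: 20 (2S)-5-hydroxy-2-[4-methoxy-3-(methoxymethoxy)-2-prenylphenyl]-7-(methoxymethoxy)-6-prenyl-2,3-dihydro-4H-chromen-4-one
Product: 21 (2S)-5,7-dihydroxy-2-(3-hydroxy-4-methoxy-2-prenylphenyl)-6-prenyl-2,3-dihydro-4H-chromen-4-one (CNP0306216.1)
Conditions: HCl (3 M in MeOH), 40 °C, short reaction time
Reagents that add atoms: none
Why: Acid-catalysed acetal exchange with methanol removes both MOM ethers; C2 is not enolisable and ring opening of a 5-hydroxyflavanone is slow in acid, and the mild temperature is chosen so that the phenols do not add to the neighbouring prenyl groups.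

**Compound list**

1 | phloroglucinol | Oc1cc(O)cc(O)c1 | starting material
2 | 5-[(triisopropylsilyl)oxy]benzene-1,3-diol | Oc1cc(O)cc(O[Si](C(C)C)(C(C)C)C(C)C)c1 | intermediate
3 | 1,3-bis(SEM-oxy)-5-[(triisopropylsilyl)oxy]benzene | C[Si](C)(C)CCOCOc1cc(OCOCC[Si](C)(C)C)cc(O[Si](C(C)C)(C(C)C)C(C)C)c1 | intermediate
4 | prenyl bromide (1-bromo-3-methylbut-2-ene) | CC(C)=CCBr | starting material
5 | [2,6-bis(SEM-oxy)-4-(triisopropylsilyloxy)phenyl]lithium | [Li]c1c(OCOCC[Si](C)(C)C)cc(O[Si](C(C)C)(C(C)C)C(C)C)cc1OCOCC[Si](C)(C)C | intermediate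
6 | 2-prenyl-1,3-bis(SEM-oxy)-5-[(triisopropylsilyl)oxy]benzene | CC(C)=CCc1c(OCOCC[Si](C)(C)C)cc(O[Si](C(C)C)(C(C)C)C(C)C)cc1OCOCC[Si](C)(C)C | intermediate
7 | 4-prenyl-3,5-bis(SEM-oxy)phenol | CC(C)=CCc1c(OCOCC[Si](C)(C)C)cc(O)cc1OCOCC[Si](C)(C)C | intermediate
8 | 5-bromo-2-methoxyphenol | COc1ccc(Br)cc1O | starting material
9 | 4-bromo-1-methoxy-2-(methoxymethoxy)benzene | COCOc1cc(Br)ccc1OC | intermediate
10 | [6-bromo-3-methoxy-2-(methoxymethoxy)phenyl]lithium | COCOc1c([Li])c(Br)ccc1OC | intermediate
11 | 1-bromo-4-methoxy-3-(methoxymethoxy)-2-prenylbenzene | COCOc1c(CC=C(C)C)c(Br)ccc1OC | intermediate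
12 | [4-methoxy-3-(methoxymethoxy)-2-prenylphenyl]lithium | COCOc1c(CC=C(C)C)c([Li])ccc1OC | intermediate
13 | 4-methoxy-3-(methoxymethoxy)-2-prenylbenzoic acid | COCOc1c(CC=C(C)C)c(C(=O)O)ccc1OC | intermediate
14 | 4-prenyl-3,5-bis(SEM-oxy)phenyl 4-methoxy-3-(methoxymethoxy)-2-prenylbenzoate | COCOc1c(CC=C(C)C)c(C(=O)Oc2cc(OCOCC[Si](C)(C)C)c(CC=C(C)C)c(OCOCC[Si](C)(C)C)c2)ccc1OC | intermediate
15 | 4-prenyl-3,5-bis(SEM-oxy)phenyl 1-[4-methoxy-3-(methoxymethoxy)-2-prenylphenyl]ethenyl ether | COCOc1c(CC=C(C)C)c(C(=C)Oc2cc(OCOCC[Si](C)(C)C)c(CC=C(C)C)c(OCOCC[Si](C)(C)C)c2)ccc1OC | intermediate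
16 | 5-({1-[4-methoxy-3-(methoxymethoxy)-2-prenylphenyl]ethenyl}oxy)-2-prenylbenzene-1,3-diol | COCOc1c(CC=C(C)C)c(C(=C)Oc2cc(O)c(CC=C(C)C)c(O)c2)ccc1OC | intermediate
17 | 4-(hydroxymethyl)-5-({1-[4-methoxy-3-(methoxymethoxy)-2-prenylphenyl]ethenyl}oxy)-2-prenylbenzene-1,3-diol | COCOc1c(CC=C(C)C)c(C(=C)Oc2cc(O)c(CC=C(C)C)c(O)c2CO)ccc1OC | intermediate
18 | 2,4-dihydroxy-6-({1-[4-methoxy-3-(methoxymethoxy)-2-prenylphenyl]ethenyl}oxy)-3-prenylbenzaldehyde | O=Cc1c(O)c(CC=C(C)C)c(O)cc1OC(=C)c1ccc(OC)c(OCOC)c1CC=C(C)C | intermediate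
19 | 2-hydroxy-4-(methoxymethoxy)-6-({1-[4-methoxy-3-(methoxymethoxy)-2-prenylphenyl]ethenyl}oxy)-3-prenylbenzaldehyde | O=Cc1c(O)c(CC=C(C)C)c(OCOC)cc1OC(=C)c1ccc(OC)c(OCOC)c1CC=C(C)C | intermediate
20 | (2S)-5-hydroxy-2-[4-methoxy-3-(methoxymethoxy)-2-prenylphenyl]-7-(methoxymethoxy)-6-prenyl-2,3-dihydro-4H-chromen-4-one | COCOc1c(OC)ccc([C@@H]2CC(=O)c3c(cc(OCOC)c(CC=C(C)C)c3O)O2)c1CC=C(C)C | intermediate
21 | (2S)-5,7-dihydroxy-2-(3-hydroxy-4-methoxy-2-prenylphenyl)-6-prenyl-2,3-dihydro-4H-chromen-4-one | COc1ccc([C@@H]2CC(=O)c3c(cc(O)c(CC=C(C)C)c3O)O2)c(CC=C(C)C)c1O | target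

**Step count**

Total: 14 steps. Longest linear sequence: 11 steps (steps 1–4, then 8–14); the ring B branch is steps 5–7.

**Steps most likely to fail**

1. Step 13 (proposed new method). Decarbonylation of the acyl rhodium hydride, unproductive binding of rhodium at the phenol side, hydride insertion with the opposite regiochemistry (five-membered ring) or poor facial selectivity may defeat the ring closure. The fallback uses known chemistry and closes ring C at O1–C2 instead, by the chalcone route. It sets out from bromide 11 and phenol 7 and returns to the route at target 21. Aryllithium 12 (from 11, n-BuLi, −78 °C) is quenched with DMF to give 4-methoxy-3-(methoxymethoxy)-2-prenylbenzaldehyde F1. Phenol 7 is ortho-formylated (MgCl2, Et3N, (CH2O)n, THF, 65 °C) through 2-(hydroxymethyl)-4-prenyl-3,5-bis(SEM-oxy)phenol F2, which is not isolated, to 2-hydroxy-5-prenyl-4,6-bis(SEM-oxy)benzaldehyde F3. MeMgBr in THF gives 2-(1-hydroxyethyl)-4-prenyl-3,5-bis(SEM-oxy)phenol F4, and MnO2 in CH2Cl2 gives 1-[2-hydroxy-5-prenyl-4,6-bis(SEM-oxy)phenyl]ethan-1-one F5. Claisen–Schmidt condensation of F5 with F1 (KOH, EtOH) gives the (E)-2′-hydroxychalcone F6, in which only the hydroxyl destined to become O1 is free. NaOAc in hot EtOH closes ring C by oxa-Michael addition to the racemic 5,7-bis(SEM-oxy) flavanone F7. Chromatography on a chiral stationary phase gives the (2S)-5,7-bis(SEM-oxy) flavanone F8; the other enantiomer is re-equilibrated through F6 and recycled. HCl in MeOH at 50 °C removes the two SEM ethers and the MOM ether of F8 to give 21.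

2. Step 11. The very electron-rich resorcinol may over-react with formaldehyde (diarylmethane formation, second formylation), the enol ether may be lost on contact with the magnesium salt or during work-up, and the double SEM cleavage of step 10 that feeds it may stall on the hindered, electron-rich ring. The fallback replaces phenoxide-directed formylation by directed lithiation before deprotection. It sets out from vinyl ether 15 and returns at aldehyde 18. n-BuLi (THF, −78 → −30 °C) should lithiate one of the two equivalent ring A positions flanked by a SEM ether and the vinyl ether oxygen to give the 2-lithio derivative of 15 F9. DMF converts it into 6-({1-[4-methoxy-3-(methoxymethoxy)-2-prenylphenyl]ethenyl}oxy)-3-prenyl-2,4-bis(SEM-oxy)benzaldehyde F10. Bu4NF in THF/DMPU at 50 °C (no diamine, which would condense with the aldehyde) removes both SEM ethers, now activated by the formyl group, to give 18.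

3. Step 6. The ortho-bromoaryllithium may lose lithium bromide (aryne formation), the bromine may migrate, or allylation may occur at the tertiary carbon. The fallback installs the side chain by sigmatropic rearrangement and metathesis. It sets out from phenol 8 and returns at bromide 11. O-Allylation (allyl bromide, K2CO3, acetone) gives 2-(allyloxy)-4-bromo-1-methoxybenzene F11. Aromatic Claisen rearrangement (N,N-diethylaniline, 190 °C) can only go to the free ortho position next to bromine and gives 3-bromo-6-methoxy-2-(prop-2-en-1-yl)phenol F12. MOMCl and i-Pr2NEt give 1-bromo-4-methoxy-3-(methoxymethoxy)-2-(prop-2-en-1-yl)benzene F13. Cross-metathesis with 2-methyl-2-butene (second-generation Grubbs catalyst, CH2Cl2, 40 °C) converts the allyl into the prenyl group of 11.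

**Further compounds**

F1 | step 13 | 4-methoxy-3-(methoxymethoxy)-2-prenylbenzaldehyde | COCOc1c(CC=C(C)C)c(C=O)ccc1OC
F2 | step 13 | 2-(hydroxymethyl)-4-prenyl-3,5-bis(SEM-oxy)phenol | OCc1c(O)cc(OCOCC[Si](C)(C)C)c(CC=C(C)C)c1OCOCC[Si](C)(C)C
F3 | step 13 | 2-hydroxy-5-prenyl-4,6-bis(SEM-oxy)benzaldehyde | O=Cc1c(O)cc(OCOCC[Si](C)(C)C)c(CC=C(C)C)c1OCOCC[Si](C)(C)C
F4 | step 13 | 2-(1-hydroxyethyl)-4-prenyl-3,5-bis(SEM-oxy)phenol (racemic) | CC(O)c1c(O)cc(OCOCC[Si](C)(C)C)c(CC=C(C)C)c1OCOCC[Si](C)(C)C
F5 | step 13 | 1-[2-hydroxy-5-prenyl-4,6-bis(SEM-oxy)phenyl]ethan-1-one | CC(=O)c1c(O)cc(OCOCC[Si](C)(C)C)c(CC=C(C)C)c1OCOCC[Si](C)(C)C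
F6 | step 13 | (E)-1-[2-hydroxy-5-prenyl-4,6-bis(SEM-oxy)phenyl]-3-[4-methoxy-3-(methoxymethoxy)-2-prenylphenyl]prop-2-en-1-one | COCOc1c(CC=C(C)C)c(/C=C/C(=O)c2c(O)cc(OCOCC[Si](C)(C)C)c(CC=C(C)C)c2OCOCC[Si](C)(C)C)ccc1OC
F7 | step 13 | racemic 2-[4-methoxy-3-(methoxymethoxy)-2-prenylphenyl]-6-prenyl-5,7-bis(SEM-oxy)-2,3-dihydro-4H-chromen-4-one | COCOc1c(OC)ccc(C2CC(=O)c3c(cc(OCOCC[Si](C)(C)C)c(CC=C(C)C)c3OCOCC[Si](C)(C)C)O2)c1CC=C(C)C
F8 | step 13 | (2S)-2-[4-methoxy-3-(methoxymethoxy)-2-prenylphenyl]-6-prenyl-5,7-bis(SEM-oxy)-2,3-dihydro-4H-chromen-4-one | COCOc1c(OC)ccc([C@@H]2CC(=O)c3c(cc(OCOCC[Si](C)(C)C)c(CC=C(C)C)c3OCOCC[Si](C)(C)C)O2)c1CC=C(C)C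
F9 | step 11 | 2-lithio derivative of 15 (lithium between the SEM ether and the vinyl ether oxygen of ring A) | [Li]c1c(OCOCC[Si](C)(C)C)c(CC=C(C)C)c(OCOCC[Si](C)(C)C)cc1OC(=C)c1ccc(OC)c(OCOC)c1CC=C(C)C
F10 | step 11 | 6-({1-[4-methoxy-3-(methoxymethoxy)-2-prenylphenyl]ethenyl}oxy)-3-prenyl-2,4-bis(SEM-oxy)benzaldehyde | O=Cc1c(OCOCC[Si](C)(C)C)c(CC=C(C)C)c(OCOCC[Si](C)(C)C)cc1OC(=C)c1ccc(OC)c(OCOC)c1CC=C(C)C
F11 | step 6 | 2-(allyloxy)-4-bromo-1-methoxybenzene | C=CCOc1cc(Br)ccc1OC
F12 | step 6 | 3-bromo-6-methoxy-2-(prop-2-en-1-yl)phenol | C=CCc1c(O)c(OC)ccc1Br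
F13 | step 6 | 1-bromo-4-methoxy-3-(methoxymethoxy)-2-(prop-2-en-1-yl)benzene | C=CCc1c(OCOC)c(OC)ccc1Br
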